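**Assumption:** the target has no stereocentre and no stereogenic alkene (the diaryl ketone rotates freely), so it is achiral and nothing stereochemical needs to be set.

## Retrosynthetic overview

1. Disconnect the ring B aryl–C(=O) bond: a fully substituted ring A salicylaldehyde (its formyl C–H) plus a 2,6-disubstituted ring B aryl iodide, joined by Pd-catalysed, hydroxyl-directed aldehyde C–H arylation; a final acid step removes two MOM ethers and a dioxolane.
2. Ring A aldehyde from m-cresol: O-methylation, Ir C–H borylation/oxidation (orcinol pattern), ortho-bromination, ortho-formylation, chlorination of the last free position.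
3. Ring B iodide from 3-bromophenol: MOM protection, Ir C–H borylation/oxidation (5-bromoresorcinol pattern), two bromine-assisted ortho-lithiations (CHO then dioxolane; prenyl from prenyl bromide), Br→I.
4. No carbocycle is built: both benzene rings are bought, and the only ring formed is the temporary dioxolane.

## Route

### Ring A fragment

**Step 1**
Reactants: 1, m-cresol (3-methylphenol)
Product: 2, 3-methylanisole
Conditions: MeI, K2CO3, acetone, reflux
Reagents that add atoms: iodomethane, CI
Why: Williamson O-methylation of a phenoxide.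

**Step 2**
Reactants: 2, 3-methylanisole
Product: 3, 3-methoxy-5-methylphenol
Conditions: [Ir(OMe)(cod)]2 (1 mol %), dtbpy (2 mol %), HBpin, hexane, 80 °C; then Oxone, acetone/H2O, rt (one pot)
Reagents that add atoms: Oxone (potassium peroxymonosulfate), OOS(=O)(=O)[O-].[K+]
Why: Sterically controlled Ir-catalysed arene C–H borylation hits the only C–H meta to both substituents, and oxidation of the C–B bond gives the phenol.

**Step 3**
Reactants: 3, 3-methoxy-5-methylphenol
Product: 4, 2-bromo-5-methoxy-3-methylphenol
Conditions: NBS (1.0 equiv), i-Pr2NH (10 mol %), CH2Cl2, −78 → 0 °C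
Reagents that add atoms: N-bromosuccinimide, O=C1CCC(=O)N1Br
Why: Amine-mediated ortho-selective electrophilic bromination of a phenol; the chosen ortho carbon is also para to OMe, so both directing effects agree, and the bromine then blocks this site.

**Step 4**
Reactants: 4, 2-bromo-5-methoxy-3-methylphenol
Product: 5, 3-bromo-2-hydroxy-6-methoxy-4-methylbenzaldehyde
Conditions: MgCl2 (anhydrous), Et3N, paraformaldehyde, MeCN, reflux; aq. HCl work-up
Reagents that add atoms: formaldehyde (as paraformaldehyde), C=O
Why: Magnesium-phenoxide-mediated ortho-formylation (Casnati–Skattebøl) is ortho-specific, and the only free ortho position is the one between OH and OMe.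

**Step 5**
Reactants: 5, 3-bromo-2-hydroxy-6-methoxy-4-methylbenzaldehyde
Product: 6, 3-bromo-5-chloro-2-hydroxy-6-methoxy-4-methylbenzaldehyde
Conditions: SO2Cl2 (1.1 equiv), CH2Cl2, 0 °C → rt, dark
Reagents that add atoms: sulfuryl chloride, O=S(=O)(Cl)Cl
Why: Electrophilic aromatic chlorination at the single remaining ring position, which is para to OH, ortho to OMe and only meta to the formyl group.

### Ring B fragment

**Step 6**
Reactants: 7, 3-bromophenol
Product: 8, 1-bromo-3-(methoxymethoxy)benzene
Conditions: MOMCl, i-Pr2NEt, CH2Cl2, 0 °C → rt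
Reagents that add atoms: chloromethyl methyl ether, COCCl
Why: Standard MOM ether formation.

**Step 7**
Reactants: 8, 1-bromo-3-(methoxymethoxy)benzene
Product: 9, 3-bromo-5-(methoxymethoxy)phenol
Conditions: [Ir(OMe)(cod)]2 (1.5 mol %), dtbpy (3 mol %), B2pin2, THF, 80 °C; then NaOH, 30 % H2O2, THF/H2O, 0 °C (one pot)
Reagents that add atoms: hydrogen peroxide, OO
Why: Ir-catalysed C–H borylation at the 5-position (meta to both Br and OMOM, the only unhindered C–H) followed by basic C–B oxidation, which leaves ArBr and MOM untouched.

**Step 8**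
Reactants: 9, 3-bromo-5-(methoxymethoxy)phenol
Product: 10, 1-bromo-3,5-bis(methoxymethoxy)benzene
Conditions: MOMCl, i-Pr2NEt, CH2Cl2, 0 °C → rt
Reagents that add atoms: chloromethyl methyl ether, COCCl
Why: Standard MOM ether formation.

**Step 9**
Reactants: 10, 1-bromo-3,5-bis(methoxymethoxy)benzene
Product: 11, 2-bromo-4,6-bis(methoxymethoxy)benzaldehyde
Conditions: 10 added to LDA (1.1 equiv), THF, −78 °C, 1 h; DMF, −78 °C → rt
Reagents that add atoms: N,N-dimethylformamide, CN(C)C=O
Why: Amide-base deprotonation ortho to bromine (C–H flanked by Br and OMOM, the site from which 3,5-dialkoxybenzynes are known to form) and formylation of the aryllithium at −78 °C before LiBr loss; LDA causes no Br–Li exchange.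

**Step 10**
Reactants: 11, 2-bromo-4,6-bis(methoxymethoxy)benzaldehyde
Product: 12, 2-[2-bromo-4,6-bis(methoxymethoxy)phenyl]-1,3-dioxolane
Conditions: TMSOCH2CH2OTMS, TMSOTf (5 mol %), CH2Cl2, −78 → −40 °C; pyridine quench
Reagents that add atoms: 1,2-bis(trimethylsilyloxy)ethane, C[Si](C)(C)OCCO[Si](C)(C)C
Why: Aprotic low-temperature (Noyori-type) acetalisation protects the hindered aldehyde without protic acid, so the MOM ethers survive.

**Step 11**
Reactants: 12, 2-[2-bromo-4,6-bis(methoxymethoxy)phenyl]-1,3-dioxolane; 13, prenyl bromide (1-bromo-3-methylbut-2-ene)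
Product: 14, 2-[2-bromo-4,6-bis(methoxymethoxy)-3-(3-methylbut-2-en-1-yl)phenyl]-1,3-dioxolane
Conditions: LDA (1.2 equiv), THF, −78 °C; CuBr·SMe2 (1.0 equiv), −78 °C; 13, −78 → −20 °C
Reagents that add atoms: none (13 is a reactant)
Why: Second bromine-assisted ortho-lithiation at the C–H between Br and OMOM, transmetalation to a thermally stable arylcopper and SN2 allylic substitution on prenyl bromide to give the linear prenyl arene.

**Step 12**
Reactants: 14, the aryl bromide above
Product: 15, 2-[2-iodo-4,6-bis(methoxymethoxy)-3-(3-methylbut-2-en-1-yl)phenyl]-1,3-dioxolane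
Conditions: t-BuLi (2.1 equiv), Et2O/THF, −78 °C; I2, −78 °C; Na2S2O3 quench
Reagents that add atoms: iodine, II
Why: Fast bromine–lithium exchange and iodinolysis convert the bromide into the iodide needed for chemoselective oxidative addition in the coupling.

### Coupling and end game

**Step 13**
Reactants: 6, 3-bromo-5-chloro-2-hydroxy-6-methoxy-4-methylbenzaldehyde (1.2 equiv); 15, the aryl iodide
Product: 16, (3-bromo-5-chloro-2-hydroxy-6-methoxy-4-methylphenyl)[2-(1,3-dioxolan-2-yl)-3,5-bis(methoxymethoxy)-6-(3-methylbut-2-en-1-yl)phenyl]methanone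
Conditions: Pd(OAc)2 (10 mol %), LiCl (1 equiv), Cs2CO3 (2 equiv), CsOPiv (30 mol %), DMF, 100 °C, Ar
Reagents that add atoms: none
Why: Proposed new method: Pd(0) adds to the C–I bond of 15 (much faster than to the hindered, phenoxide-deactivated C–Br or the C–Cl of 6 under phosphine-free conditions), the caesium phenoxide of 6 displaces iodide, and the now-proximal formyl C–H is cleaved by pivalate-assisted concerted metalation–deprotonation to give a five-membered aroyl(aryl)palladate chelate whose C(acyl)–C(aryl) reductive elimination is fast (sp2 acyl carbon, relief of strain) and releases the hydrogen-bonded 2-hydroxybenzophenone; the closest known reaction is the Pd-catalysed, hydroxyl-directed coupling of simple salicylaldehydes with unhindered aryl iodides to give 2-hydroxybenzophenones, which has not been shown for 2,6-disubstituted aryl iodides, tetra-ortho-substituted products or bromo/chloro-bearing salicylaldehydes.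

**Step 14**
Reactants: 16, the protected benzophenone
Product: 17, Pestalone G, 2-(3-bromo-5-chloro-2-hydroxy-6-methoxy-4-methylbenzoyl)-4,6-dihydroxy-3-(3-methylbut-2-en-1-yl)benzaldehyde
Conditions: 3 M aq. HCl/THF/MeOH (1:2:2), 40 °C, monitored closely; then THF/H2O, rt
Reagents that add atoms: water, O
Why: Acid-catalysed acetal hydrolysis removes both MOM ethers and the dioxolane in one operation, while the aryl OMe, ArBr and ArCl are inert and mild conditions limit prenyl cyclisation.

## Compound list

1 | m-cresol (3-methylphenol) | Cc1cccc(O)c1 | starting material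
2 | 3-methylanisole | COc1cccc(C)c1 | intermediate
3 | 3-methoxy-5-methylphenol | COc1cc(C)cc(O)c1 | intermediate
4 | 2-bromo-5-methoxy-3-methylphenol | COc1cc(O)c(Br)c(C)c1 | intermediate
5 | 3-bromo-2-hydroxy-6-methoxy-4-methylbenzaldehyde | COc1cc(C)c(Br)c(O)c1C=O | intermediate
6 | 3-bromo-5-chloro-2-hydroxy-6-methoxy-4-methylbenzaldehyde | COc1c(Cl)c(C)c(Br)c(O)c1C=O | intermediate
7 | 3-bromophenol | Oc1cccc(Br)c1 | starting material
8 | 1-bromo-3-(methoxymethoxy)benzene | COCOc1cccc(Br)c1 | intermediate
9 | 3-bromo-5-(methoxymethoxy)phenol | COCOc1cc(O)cc(Br)c1 | intermediate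
10 | 1-bromo-3,5-bis(methoxymethoxy)benzene | COCOc1cc(Br)cc(OCOC)c1 | intermediate
11 | 2-bromo-4,6-bis(methoxymethoxy)benzaldehyde | COCOc1cc(Br)c(C=O)c(OCOC)c1 | intermediate
12 | 2-[2-bromo-4,6-bis(methoxymethoxy)phenyl]-1,3-dioxolane | COCOc1cc(Br)c(C2OCCO2)c(OCOC)c1 | intermediate
13 | prenyl bromide (1-bromo-3-methylbut-2-ene) | CC(C)=CCBr | starting material
14 | 2-[2-bromo-4,6-bis(methoxymethoxy)-3-(3-methylbut-2-en-1-yl)phenyl]-1,3-dioxolane | COCOc1cc(OCOC)c(C2OCCO2)c(Br)c1CC=C(C)C | intermediate
15 | 2-[2-iodo-4,6-bis(methoxymethoxy)-3-(3-methylbut-2-en-1-yl)phenyl]-1,3-dioxolane | COCOc1cc(OCOC)c(C2OCCO2)c(I)c1CC=C(C)C | intermediate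
16 | (3-bromo-5-chloro-2-hydroxy-6-methoxy-4-methylphenyl)[2-(1,3-dioxolan-2-yl)-3,5-bis(methoxymethoxy)-6-(3-methylbut-2-en-1-yl)phenyl]methanone | COc1c(Cl)c(C)c(Br)c(O)c1C(=O)c1c(C2OCCO2)c(OCOC)cc(OCOC)c1CC=C(C)C | intermediate
17 | Pestalone G | COc1c(Cl)c(C)c(Br)c(O)c1C(=O)c1c(C=O)c(O)cc(O)c1CC=C(C)C | target

## Summary

**Total steps:** 14.
**Longest linear sequence:** 9 (steps 6–12, then 13 and 14); the ring A branch is 5 steps (1–5) before the coupling.

**Steps most likely to fail**

1. **Step 13 (proposed new coupling).** Risks are failure of C–H cleavage or reductive elimination at a tetra-ortho-substituted centre, O-arylation, or competing insertion into the ArBr of 6. Fallback (known chemistry): Br–Li exchange on bromide 14 (t-BuLi, −78 °C), 1,2-addition to the MOM ether of aldehyde 6, Dess–Martin oxidation of the diarylmethanol, then step 14.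
2. **Step 9 (and step 11, same logic).** Deprotonation may occur between the two OMOM groups instead of next to bromine, or the ortho-bromoaryllithium may lose LiBr. Fallback: replace deprotonation by electrophilic iodination of 10 (NIS, para to OMOM) followed by chemoselective I/Mg exchange (i-PrMgCl·LiCl, −40 °C) and DMF quench, which fixes the position by halogen placement and gives a more stable ortho-bromoaryl Grignard.
3. **Step 14 (global acid deprotection).** The phenol ortho to the prenyl group can cyclise to a chroman, or HCl can add to the alkene. Fallback: carry the ring B phenols as SEM ethers (SEMCl in steps 6 and 8), release them with fluoride while the aldehyde is still masked, then open the dioxolane with PPTS in wet acetone so no strong acid meets the prenyl phenol.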